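**Retrosynthetic overview**
1. The target comes from its mono-pivalate by ester methanolysis (last step, no skeletal change).
2. The dihydropyran ring is disconnected at the O1–C2 bond: enantioselective 6-endo addition of a phenol OH to the styrene of a 2-cinnamylresorcinol, which is made in the same flask by Friedel–Crafts allylation of a 4-substituted resorcinol with a 1-arylallyl alcohol. This closure sets C-2 as (S).
3. The 4-substituted resorcinol, which already carries the complete (R)-1,3-diarylpropyl arm, comes from a tribenzylated β,β-diaryl ketone by one hydrogenolysis (O-benzyl cleavage and C=O to CH2).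
4. The β,β-diaryl ketone comes from a chalcone and an arylboronic acid by rhodium-catalysed asymmetric 1,4-addition, which sets the (R) methine. The chalcone comes from a Claisen–Schmidt condensation followed by O-pivaloylation.
5. Ring order: the four benzene rings are bought; the dihydropyran ring is the only ring formed and is closed last, on the fully assembled carbon skeleton.

Assumption: compounds 1, 2, 5 and 9 are bought as catalogue materials; the ligand enantiomer in step 3 is the one predicted by the usual facial model, and the catalyst enantiomer in step 6 is chosen by screening.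

Step 1
Reactants: 1 2,4-bis(benzyloxy)benzaldehyde; 2 1-(4-hydroxy-2-methoxyphenyl)ethan-1-one
Product: 3 (E)-3-[2,4-bis(benzyloxy)phenyl]-1-(4-hydroxy-2-methoxyphenyl)prop-2-en-1-one
Conditions: KOH (4 equiv, 50% aq), EtOH, rt → 45 °C, 24 h; then 1 M HCl
Reagents that add atoms: none
Why: Claisen–Schmidt aldol condensation of the ketone enolate (formed despite the phenoxide by using excess KOH) with the non-enolisable aldehyde, where E1cB dehydration gives only the (E)-enone and the benzyl ethers are base-stable.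

Step 2
Reactants: 3 (E)-3-[2,4-bis(benzyloxy)phenyl]-1-(4-hydroxy-2-methoxyphenyl)prop-2-en-1-one
Product: 4 4-{(E)-3-[2,4-bis(benzyloxy)phenyl]prop-2-enoyl}-3-methoxyphenyl pivalate
Conditions: PivCl (1.2 equiv), Et3N, DMAP (5 mol%), CH2Cl2, 0 °C → rt
Reagents that add atoms: pivaloyl chloride, CC(C)(C)C(=O)Cl
Why: DMAP-catalysed O-acylation of the only free phenol installs a robust electron-withdrawing ester that later stops this resorcinol-type ring from competing as a Friedel–Crafts nucleophile in step 6.

Step 3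
Reactants: 4 4-{(E)-3-[2,4-bis(benzyloxy)phenyl]prop-2-enoyl}-3-methoxyphenyl pivalate; 5 [4-(benzyloxy)phenyl]boronic acid
Product: 6 4-{(3R)-3-[2,4-bis(benzyloxy)phenyl]-3-[4-(benzyloxy)phenyl]propanoyl}-3-methoxyphenyl pivalate
Conditions: [Rh(OH)(cod)]2 (1.5 mol%), (S)-BINAP (3.3 mol%), 5 (2.5 equiv), 1,4-dioxane/H2O 10:1, 50 °C
Reagents that add atoms: none
Why: Hayashi–Miyaura rhodium-catalysed asymmetric 1,4-addition, in which the aryl–Rh/(S)-BINAP species is predicted to add to the α-si face of the (E)-enone and so set the (R) diaryl methine (the sense is checked on the first run and (R)-BINAP is used if it is reversed).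

Step 4
Reactants: 6 4-{(3R)-3-[2,4-bis(benzyloxy)phenyl]-3-[4-(benzyloxy)phenyl]propanoyl}-3-methoxyphenyl pivalate
Product: 8 4-[(3R)-3-(2,4-dihydroxyphenyl)-3-(4-hydroxyphenyl)propyl]-3-methoxyphenyl pivalate, via triphenol ketone 7 (not isolated)
Conditions: H2 (5 bar), Pd/C (10 wt% Pd on carbon), EtOAc/AcOH 1:1, HClO4 (0.2 equiv), rt → 40 °C
Reagents that add atoms: none
Why: Catalytic hydrogenolysis cleaves the three benzyl ethers first and then, under acid, takes the electron-rich aryl ketone through its benzylic alcohol to CH2, while the pivalate, the methyl ether and the non-activated methine stereocentre are untouched.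

Step 5
Reactants: 9 5-hydroxy-2-methoxybenzaldehyde
Product: 10 rac-1-(5-hydroxy-2-methoxyphenyl)prop-2-en-1-ol
Conditions: CH2=CHMgBr (2.5 equiv), THF, −40 → 0 °C; aq NH4Cl
Reagents that add atoms: vinylmagnesium bromide, C=C[Mg]Br
Why: Grignard 1,2-addition to the aldehyde after sacrificial deprotonation of the phenol, where the carbinol stereocentre is irrelevant because it is ionised in step 6.

Step 6
Reactants: 8 4-[(3R)-3-(2,4-dihydroxyphenyl)-3-(4-hydroxyphenyl)propyl]-3-methoxyphenyl pivalate; 10 rac-1-(5-hydroxy-2-methoxyphenyl)prop-2-en-1-ol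
Product: 12 4-{(3R)-3-[(2S)-7-hydroxy-2-(5-hydroxy-2-methoxyphenyl)-3,4-dihydro-2H-chromen-6-yl]-3-(4-hydroxyphenyl)propyl}-3-methoxyphenyl pivalate, via cinnamylresorcinol 11 (not isolated)
Conditions: IDPi Brønsted acid (whichever enantiomer leads to 2S; BINOL-derived imidodiphosphorimidate, N-triflyl core, 3,3′-aryl = 3,5-(CF3)2C6H3 as starting point; 5 mol%), 10 (1.3 equiv, slow addition), 5 Å MS, CH2Cl2, −40 → 0 °C; Et3N quench
Reagents that add atoms: none
Why: Proposed new method: a confined chiral Brønsted acid runs a dehydrative (3+3) annulation in which it first ionises 10 to the aryl-allyl cation, which alkylates the most nucleophilic carbon of 8 (the free resorcinol position para to one OH and ortho to the other; the pivalate-deactivated and mono-oxygenated rings should not compete) through its unhindered terminus to give (E)-cinnamylphenol 11, and then protonates the styrene of 11 at the carbon next to the CH2 to give an ortho-methoxy-stabilised benzylic cation held as a contact ion pair in the chiral pocket with the neighbouring phenol OH hydrogen-bonded to the anion, so that 6-endo C–O bond formation closes the pyran ring on one face and sets C-2 as (S) under catalyst control (the remote (R) centre is a bystander and the C-2 epimers are diastereomers, so selectivity is read directly by HPLC); the closest known reactions are the racemic acid-catalysed one-pot phenol plus cinnamyl alcohol flavan annulation and IDPi-catalysed asymmetric intramolecular hydroalkoxylation of simple alkenes by aliphatic alcohols, whereas a phenol nucleophile, a styrenyl 6-endo closure to a 2-arylchroman and the tandem with the allylation have not been shown enantioselectively.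

Step 7
Reactants: 12 4-{(3R)-3-[(2S)-7-hydroxy-2-(5-hydroxy-2-methoxyphenyl)-3,4-dihydro-2H-chromen-6-yl]-3-(4-hydroxyphenyl)propyl}-3-methoxyphenyl pivalate
Product: 13 4-{(3R)-3-[(2S)-7-hydroxy-2-(5-hydroxy-2-methoxyphenyl)-3,4-dihydro-2H-chromen-6-yl]-3-(4-hydroxyphenyl)propyl}-3-methoxyphenol
Conditions: K2CO3 (3 equiv), MeOH (degassed), Ar, rt; then 1 M HCl to pH 5
Reagents that add atoms: none
Why: Base-mediated methanolysis (transesterification) of the aryl pivalate, which leaves the chroman ether, the methyl ethers and both stereocentres (neither is acidic nor next to a carbonyl) untouched.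

**Compound list**
1 | 2,4-bis(benzyloxy)benzaldehyde | O=Cc1ccc(OCc2ccccc2)cc1OCc1ccccc1 | starting material
2 | 1-(4-hydroxy-2-methoxyphenyl)ethan-1-one | CC(=O)c1ccc(O)cc1OC | starting material
3 | (E)-3-[2,4-bis(benzyloxy)phenyl]-1-(4-hydroxy-2-methoxyphenyl)prop-2-en-1-one | COc1cc(O)ccc1C(=O)/C=C/c1ccc(OCc2ccccc2)cc1OCc1ccccc1 | intermediate
4 | 4-{(E)-3-[2,4-bis(benzyloxy)phenyl]prop-2-enoyl}-3-methoxyphenyl pivalate | COc1cc(OC(=O)C(C)(C)C)ccc1C(=O)/C=C/c1ccc(OCc2ccccc2)cc1OCc1ccccc1 | intermediate
5 | [4-(benzyloxy)phenyl]boronic acid | OB(O)c1ccc(OCc2ccccc2)cc1 | starting material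
6 | 4-{(3R)-3-[2,4-bis(benzyloxy)phenyl]-3-[4-(benzyloxy)phenyl]propanoyl}-3-methoxyphenyl pivalate | COc1cc(OC(=O)C(C)(C)C)ccc1C(=O)C[C@H](c1ccc(OCc2ccccc2)cc1)c1ccc(OCc2ccccc2)cc1OCc1ccccc1 | intermediate
7 | 4-[(3R)-3-(2,4-dihydroxyphenyl)-3-(4-hydroxyphenyl)propanoyl]-3-methoxyphenyl pivalate (triphenol ketone, not isolated) | COc1cc(OC(=O)C(C)(C)C)ccc1C(=O)C[C@H](c1ccc(O)cc1)c1ccc(O)cc1O | intermediate
8 | 4-[(3R)-3-(2,4-dihydroxyphenyl)-3-(4-hydroxyphenyl)propyl]-3-methoxyphenyl pivalate | COc1cc(OC(=O)C(C)(C)C)ccc1CC[C@H](c1ccc(O)cc1)c1ccc(O)cc1O | intermediate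
9 | 5-hydroxy-2-methoxybenzaldehyde | COc1ccc(O)cc1C=O | starting material
10 | rac-1-(5-hydroxy-2-methoxyphenyl)prop-2-en-1-ol | COc1ccc(O)cc1C(O)C=C | intermediate
11 | 4-[(3R)-3-{2,4-dihydroxy-5-[(2E)-3-(5-hydroxy-2-methoxyphenyl)prop-2-en-1-yl]phenyl}-3-(4-hydroxyphenyl)propyl]-3-methoxyphenyl pivalate (cinnamylresorcinol, not isolated) | COc1cc(OC(=O)C(C)(C)C)ccc1CC[C@H](c1ccc(O)cc1)c1cc(C/C=C/c2cc(O)ccc2OC)c(O)cc1O | intermediate
12 | 4-{(3R)-3-[(2S)-7-hydroxy-2-(5-hydroxy-2-methoxyphenyl)-3,4-dihydro-2H-chromen-6-yl]-3-(4-hydroxyphenyl)propyl}-3-methoxyphenyl pivalate | COc1cc(OC(=O)C(C)(C)C)ccc1CC[C@H](c1ccc(O)cc1)c1cc2c(cc1O)O[C@H](c1cc(O)ccc1OC)CC2 | intermediate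
13 | 4-{(3R)-3-[(2S)-7-hydroxy-2-(5-hydroxy-2-methoxyphenyl)-3,4-dihydro-2H-chromen-6-yl]-3-(4-hydroxyphenyl)propyl}-3-methoxyphenol | COc1cc(O)ccc1CC[C@H](c1ccc(O)cc1)c1cc2c(cc1O)O[C@H](c1cc(O)ccc1OC)CC2 | target

**Step count**
Total: 7 steps. Longest linear sequence: 6 steps (steps 1, 2, 3, 4, 6, 7); step 5 is a one-step side branch.

**Three steps most likely to fail**

Risk 1, step 6 (the proposed new annulation). Possible failures are low face selectivity at C-2, allylation at the wrong carbon, catalyst inhibition by the released water, and acid-mediated ring opening that erodes C-2 or the methine. The fallback uses known chemistry, sets out from 8 (with 10) and returns at 12. Alcohol 10 is oxidised with MnO2 (CH2Cl2, rt) to the aryl vinyl ketone 1-(5-hydroxy-2-methoxyphenyl)prop-2-en-1-one F1. Acid-catalysed conjugate Friedel–Crafts addition of 8 to F1 with cyclodehydration (p-TsOH, toluene, 60 °C) gives the enol ether 4-{(3R)-3-[7-hydroxy-2-(5-hydroxy-2-methoxyphenyl)-4H-chromen-6-yl]-3-(4-hydroxyphenyl)propyl}-3-methoxyphenyl pivalate F2. Iridium-catalysed asymmetric hydrogenation of the 2-aryl-4H-chromene double bond ([Ir(cod)(tBu-PHOX)][B(3,5-(CF3)2C6H3)4], H2 50 bar, CH2Cl2; ligand enantiomer chosen for 2S), an established route to 2-arylchromans, then gives 12.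

Risk 2, step 4 (one-pot debenzylation and ketone deoxygenation). Once the ortho phenol is free it can close onto the ketone carbon, and the resulting ring-closed benzylic ethers may be hydrogenolysed only slowly, so the reaction can stall short of the CH2 compound. The fallback sets out from 6 and returns at 8. Ionic hydrogenation of fully benzylated 6 (Et3SiH, CF3CO2H, CH2Cl2, 0 °C), where no free phenol can interfere, gives the methylene compound 4-{(3R)-3-[2,4-bis(benzyloxy)phenyl]-3-[4-(benzyloxy)phenyl]propyl}-3-methoxyphenyl pivalate F3. Neutral hydrogenolysis (H2 1 bar, Pd/C, EtOAc/EtOH, rt) then removes the three benzyl groups to give 8.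

Risk 3, step 3 (asymmetric 1,4-addition). The β-aryl group of 4 is ortho-substituted and electron-rich, which may slow insertion and lower the ee. The fallback exchanges the roles of the two aryl groups at the stereocentre; it sets out from 2 and returns at 6. Claisen–Schmidt condensation of 2 with 4-(benzyloxy)benzaldehyde (KOH, EtOH) gives (E)-3-[4-(benzyloxy)phenyl]-1-(4-hydroxy-2-methoxyphenyl)prop-2-en-1-one F4. Pivaloylation (PivCl, Et3N, DMAP) gives 4-{(E)-3-[4-(benzyloxy)phenyl]prop-2-enoyl}-3-methoxyphenyl pivalate F5. Addition of [2,4-bis(benzyloxy)phenyl]boronic acid to this unhindered enone with [Rh(OH)(cod)]2 and the opposite ligand enantiomer, (R)-BINAP, then gives 6.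

**Further compounds**
F1 | step 6 | 1-(5-hydroxy-2-methoxyphenyl)prop-2-en-1-one | COc1ccc(O)cc1C(=O)C=C
F2 | step 6 | 4-{(3R)-3-[7-hydroxy-2-(5-hydroxy-2-methoxyphenyl)-4H-chromen-6-yl]-3-(4-hydroxyphenyl)propyl}-3-methoxyphenyl pivalate | COc1cc(OC(=O)C(C)(C)C)ccc1CC[C@H](c1ccc(O)cc1)c1cc2c(cc1O)OC(c1cc(O)ccc1OC)=CC2
F3 | step 4 | 4-{(3R)-3-[2,4-bis(benzyloxy)phenyl]-3-[4-(benzyloxy)phenyl]propyl}-3-methoxyphenyl pivalate | COc1cc(OC(=O)C(C)(C)C)ccc1CC[C@H](c1ccc(OCc2ccccc2)cc1)c1ccc(OCc2ccccc2)cc1OCc1ccccc1
F4 | step 3 | (E)-3-[4-(benzyloxy)phenyl]-1-(4-hydroxy-2-methoxyphenyl)prop-2-en-1-one | COc1cc(O)ccc1C(=O)/C=C/c1ccc(OCc2ccccc2)cc1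
F5 | step 3 | 4-{(E)-3-[4-(benzyloxy)phenyl]prop-2-enoyl}-3-methoxyphenyl pivalate | COc1cc(OC(=O)C(C)(C)C)ccc1C(=O)/C=C/c1ccc(OCc2ccccc2)cc1
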